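**Retrosynthetic overview**
- Feature: the ester carbonyl carbon C1 ends an unbranched, unfunctionalised C2–C28 alkyl chain. The only ring is the benzene ring of the benzyl group, bought intact in benzyl alcohol, and there is no stereocentre.
- Key disconnection: C1–C2 and C1–O(benzyl) are cut together, leaving a linear internal C27 alkene, carbon monoxide and benzyl alcohol (forward: chain-walking benzyloxycarbonylation).
- The alkene comes from heptacosan-14-ol by dehydration, and the alcohol from the symmetric 14-heptacosanone by hydride reduction; the symmetry makes both directions of elimination identical.
- Ring formation: none; no ring is closed anywhere in the route.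

Key step: step 3

Assumption: heptacos-13-ene is used as the mixture of E and Z isomers (with any positional isomers from acid-catalysed migration) that the dehydration delivers. It is drawn as the E isomer, and every isomer should give the same ester in the key step. C1–C28 number the octacosanoate chain from the ester carbonyl.

Step 1
Reactants: 1 14-heptacosanone (heptacosan-14-one)
Product: 2 heptacosan-14-ol
Conditions: NaBH4, THF/EtOH, 50 °C; then aq. HCl
Reagents that add atoms: none
Why: Hydride reduction of an unhindered dialkyl ketone with NaBH4 (carbonyl reduction) should be clean because no other functional group is present, and C14 carries two identical tridecyl chains, so no stereocentre arises.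

Step 2
Reactants: 2 heptacosan-14-ol
Product: 3 heptacos-13-ene (mixture of E and Z isomers, drawn E)
Conditions: TsOH·H2O (cat.), neat melt, 160 °C, N2 sweep to remove water; then hexane, silica plug
Reagents that add atoms: none
Why: Acid-catalysed E1 dehydration of the secondary alcohol should give the internal alkene; since 2 is symmetric, proton loss from C13 or C15 gives the same C13=C14 alkene, and any E/Z or positional isomers formed in the acid are harmless because step 3 converges them.

Step 3
Reactants: 3 heptacos-13-ene; 4 carbon monoxide; 5 benzyl alcohol
Product: 7 benzyl octacosanoate, via heptacos-1-ene 6 (not isolated)
Conditions: Pd(OAc)2 (2 mol %), 1,2-bis(di-tert-butylphosphinomethyl)benzene (10 mol %), CH3SO3H (20 mol %), CO (20 bar), BnOH (10 equiv.), toluene, 90 °C; then silica plug, recrystallisation from acetone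
Reagents that add atoms: carbon monoxide (reactant 4), [C-]#[O+]; benzyl alcohol (reactant 5), OCc1ccccc1
Why: Pd(OAc)2, the diphosphine and CH3SO3H should form a cationic divalent palladium hydride that adds across C13=C14 of 3 and walks along the chain by reversible β-hydride elimination and reinsertion, passing through every positional isomer up to the terminal alkene 6 and the primary alkyl. CO inserts reversibly into all of these alkyls, which forms C1–C2, but only the unhindered linear acyl is cleaved by benzyl alcohol at a useful rate; this alcoholysis forms C1–O and returns the hydride. The closest known reaction type is the isomerising alkoxycarbonylation of internal alkenes and unsaturated fatty acid esters with palladium and bulky chelating bis(di-tert-butylphosphino) ligands, applied here with benzyl alcohol as the nucleophile. No ring is closed and no stereocentre is formed. The selectivity needed is linear over branched carbonylation; it is secured by the tert-butyl groups on phosphorus, which block alcoholysis of every secondary acyl. The substrate supports this because it is a plain hydrocarbon with no group that could hold the catalyst mid-chain and both chain ends lead to the same ester, so every E, Z or positional isomer should converge on 7.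

**Compound list**
1 | 14-heptacosanone (heptacosan-14-one) | CCCCCCCCCCCCCC(=O)CCCCCCCCCCCCC | starting material
2 | heptacosan-14-ol | CCCCCCCCCCCCCC(O)CCCCCCCCCCCCC | intermediate
3 | heptacos-13-ene (E/Z mixture, drawn E) | CCCCCCCCCCCC/C=C/CCCCCCCCCCCCC | intermediate
4 | carbon monoxide | [C-]#[O+] | starting material
5 | benzyl alcohol | OCc1ccccc1 | starting material
6 | heptacos-1-ene (terminal isomer, not isolated) | C=CCCCCCCCCCCCCCCCCCCCCCCCCC | intermediate
7 | benzyl octacosanoate | CCCCCCCCCCCCCCCCCCCCCCCCCCCC(=O)OCc1ccccc1 | target

**Total step count:** 3
**Longest linear sequence:** 3 steps (1 → 2 → 3 → 7)

**Steps most likely to fail**

Step 3 (key step). The catalysis may stall in the benzyl alcohol medium. The bulkier, less polar alcohol should cleave the linear acyl more slowly than methanol does. Acid-catalysed self-condensation of benzyl alcohol would consume the nucleophile and release water. The hydride may decay to palladium metal before it reaches the chain end. The fallback sets out from 3 and 4 and comes back at 7. The same isomerising carbonylation is run in methanol, the medium in which this catalyst system is best established, and should give methyl octacosanoate F1. In a separate operation F1 is heated with benzyl alcohol 5 and catalytic Ti(OiPr)4 while methanol distils off, which should give 7. The benzyl group then enters by acyl transfer and not in the carbonylation itself.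

Step 2. In the hot acidic melt the secondary cation may be diverted into intermolecular ether formation and cationic oligomerisation of the alkene, and the dehydration may stop short of completion. The fallback sets out from 2 and comes back at 3 by a Chugaev elimination. Alcohol 2 is treated with NaH, CS2 and MeI in THF to give O-(heptacosan-14-yl) S-methyl dithiocarbonate F2. F2 is pyrolysed neat at about 200 °C, and the concerted syn elimination should deliver 3 without acid or cationic intermediates.

Step 1. The waxy ketone and the alkoxyborates formed from it may stay out of solution, so that hydride transfer stops at partial conversion. The fallback sets out from 1 and comes back at 3, bypassing 2. Ketone 1 is condensed with p-toluenesulfonylhydrazide in hot THF/EtOH to give heptacosan-14-one p-toluenesulfonylhydrazone F3. A Shapiro reaction of F3 with n-BuLi (2 equiv.) in THF/TMEDA, quenched with water, should give 3; the material is expected to be rich in the Z isomer, which is immaterial for step 3.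

**Further compounds**
F1 | step 3 | methyl octacosanoate | CCCCCCCCCCCCCCCCCCCCCCCCCCCC(=O)OC
F2 | step 2 | O-(heptacosan-14-yl) S-methyl dithiocarbonate | CCCCCCCCCCCCCC(OC(=S)SC)CCCCCCCCCCCCC
F3 | step 1 | heptacosan-14-one p-toluenesulfonylhydrazone | CCCCCCCCCCCCCC(=NNS(=O)(=O)c1ccc(C)cc1)CCCCCCCCCCCCC
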